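Ring A is opened at C1–C2, the bond between its two unsubstituted methylenes: C1 hangs on quaternary C10 and C2 leads through C3 to C4 (labdane numbering). This turns C1 into a vinyl group on C10 and C2–C3 into an allyl group on C4 of a ring-B cyclohexanone, where the two arms sit trans-diequatorial across C5–C10. Ring-closing metathesis of this 1,7-diene forges C1=C2 and the trans-decalin in one operation; one hydrogenation then saturates it together with the C9 alkylidene. The diene comes from an Ireland–Claisen chirality transfer, an allylic oxidation and a vinyl-cuprate/aldol coupling; C4 is methylated later under ring control.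

Key step: step 10

Remark: atom labels C1–C20 follow labdane numbering (ring A = C1–C5, C10; ring B = C5–C10; C17 exocyclic methylene carbon, C18 equatorial methyl and C19 axial oxygenated carbon on C4, C20 methyl on C10, side chain C11–C16).
Remark: the ester-bearing C4 is carried as an inconsequential epimer mixture (no descriptor in the SMILES) from step 3 until it becomes quaternary in step 14; the aldol centres of 14 and 15 and the alkene geometry of 16 and 17 are likewise left open because later steps erase them.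
Assumption: (2R)-2-methylbutanoic acid (24) and methyl hydrogen (3R)-3-methylglutarate (10) are taken as commercially available, enantiopure starting materials.

Step 1
Reactants: 1 2-methylcyclohex-2-en-1-one
Product: 2 (1R)-2-methylcyclohex-2-en-1-ol
Conditions: (S)-2-methyl-CBS-oxazaborolidine (10 mol%), BH3·SMe2, THF, −20 °C; MeOH quench
Reagents that add atoms: none
Why: Corey–Bakshi–Shibata reduction, in which the methyl-substituted alkene arm acts as the large group, so the (S)-oxazaborolidine should deliver hydride to give the (R)-carbinol (the future C9–O bond) that later dictates C5.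

Step 2
Reactants: 2 (1R)-2-methylcyclohex-2-en-1-ol; 3 pent-4-enoyl chloride
Product: 4 (1R)-2-methylcyclohex-2-en-1-yl pent-4-enoate
Conditions: pyridine, DMAP (cat.), CH2Cl2, 0 °C to rt
Reagents that add atoms: none
Why: DMAP-catalysed O-acylation of the allylic alcohol by the acid chloride, with no change at the carbinol centre.

Step 3
Reactants: 4 (1R)-2-methylcyclohex-2-en-1-yl pent-4-enoate
Product: 7 2-[(1R)-2-methylcyclohex-2-en-1-yl]pent-4-enoic acid (C4 epimers), via silyl ketene acetal 5 (not isolated), via trimethylsilyl ester 6 (not isolated)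
Conditions: LiN(iPr)2, THF, −78 °C; Me3SiCl; warm to 60 °C; 1 M HCl
Reagents that add atoms: none
Why: Ireland–Claisen rearrangement, in which the silyl ketene acetal undergoes a suprafacial [3,3] shift across the cyclohexenyl unit, so the C9–O stereocentre is transferred to C5 (R) while the C9=C10 alkene and the allyl-bearing ester α-carbon C4 are formed.

Step 4
Reactants: 7 2-[(1R)-2-methylcyclohex-2-en-1-yl]pent-4-enoic acid
Product: 8 methyl 2-[(1R)-2-methylcyclohex-2-en-1-yl]pent-4-enoate
Conditions: MeI, K2CO3, DMF, rt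
Reagents that add atoms: iodomethane CI
Why: SN2 O-methylation of the carboxylate gives the methyl ester needed for the later organometallic and enolate chemistry.

Step 5
Reactants: 8 methyl 2-[(1R)-2-methylcyclohex-2-en-1-yl]pent-4-enoate
Product: 9 methyl 2-[(1R)-2-methyl-4-oxocyclohex-2-en-1-yl]pent-4-enoate
Conditions: Rh2(cap)4 (dirhodium tetrakis(caprolactamate), 1 mol%), t-BuOOH, K2CO3 (cat.), CH2Cl2, rt
Reagents that add atoms: tert-butyl hydroperoxide CC(C)(C)OO
Why: allylic C–H oxidation by a tert-butylperoxyl radical chain, in which hydrogen abstraction should be fastest at the unhindered ring methylene C8 next to the electron-rich trisubstituted alkene, giving the C8 ketone conjugated with C9=C10 while the terminal alkene is much less reactive.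

Step 6
Reactants: 10 (3R)-5-methoxy-3-methyl-5-oxopentanoic acid
Product: 11 methyl (3R)-5-hydroxy-3-methylpentanoate
Conditions: BH3·SMe2, THF, −10 °C to rt; MeOH quench
Reagents that add atoms: none
Why: chemoselective borane reduction, in which the acid is reduced through its acyloxyborane much faster than the methyl ester and the C13 stereocentre is untouched.

Step 7
Reactants: 11 methyl (3R)-5-hydroxy-3-methylpentanoate
Product: 12 methyl (3R)-3-methyl-5-oxopentanoate
Conditions: Dess–Martin periodinane, CH2Cl2, 0 °C to rt (crude 11 used at once)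
Reagents that add atoms: none
Why: Dess–Martin oxidation of the primary alcohol to the aldehyde under neutral conditions, run immediately so that lactonisation of 11 cannot compete.

Step 8
Reactants: 9 methyl 2-[(1R)-2-methyl-4-oxocyclohex-2-en-1-yl]pent-4-enoate; 12 methyl (3R)-3-methyl-5-oxopentanoate
Product: 14 methyl (3R)-5-[(2R,3R)-2-ethenyl-3-(1-methoxy-1-oxopent-4-en-2-yl)-2-methyl-6-oxocyclohexyl]-5-hydroxy-3-methylpentanoate (diastereomer mixture), via bromomagnesium enolate 13 (not isolated)
Conditions: CH2=CHMgBr, CuBr·SMe2 (20 mol%), THF, −78 to −40 °C; then 12, −78 °C; aq. NH4Cl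
Reagents that add atoms: vinylmagnesium bromide C=C[Mg]Br
Why: copper-catalysed conjugate addition followed by aldol capture of the regiodefined enolate, in which the enone reacts through the half-chair with the C5 arm pseudoaxial so that vinyl enters C10 anti to it, setting the C10 quaternary centre with methyl cis and vinyl trans to the C5 arm.

Step 9
Reactants: 14 methyl (3R)-5-[(2R,3R)-2-ethenyl-3-(1-methoxy-1-oxopent-4-en-2-yl)-2-methyl-6-oxocyclohexyl]-5-hydroxy-3-methylpentanoate
Product: 16 methyl (3R)-5-[(2R,3R)-2-ethenyl-3-(1-methoxy-1-oxopent-4-en-2-yl)-2-methyl-6-oxocyclohexylidene]-3-methylpentanoate, via aldol mesylate 15 (not isolated)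
Conditions: MeSO2Cl, Et3N, CH2Cl2, 0 °C; then DBU, rt
Reagents that add atoms: none
Why: mesylation and E1cB elimination through the C9 enolate should give the conjugated exocyclic C9=C11 enone, whose geometry is immaterial.

Step 10
Reactants: 16 methyl (3R)-5-[(2R,3R)-2-ethenyl-3-(1-methoxy-1-oxopent-4-en-2-yl)-2-methyl-6-oxocyclohexylidene]-3-methylpentanoate
Product: 17 dimethyl (5R,10R,13R)-8-oxo-17,18-dinorlabda-1,9(11)-diene-15,19-dioate (trans-fused; C4 epimers)
Conditions: second-generation Grubbs catalyst (H2IMes)(PCy3)Cl2Ru=CHPh (5 mol%), CH2Cl2 (0.005 M), 40 °C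
Reagents that add atoms: none
Why: The ruthenium alkylidene loads onto the unhindered allyl terminus (C2), engages the neopentylic C10 vinyl group in an intramolecular [2+2] cycloaddition, and cycloreversion of the ruthenacyclobutane expels ethene and forms the C1=C2 bond. The closest known reaction type is ring-closing olefin metathesis of 1,7-dienes to cyclohexenes, including trans-fused octalins with one alkene on a quaternary carbon. Ring A, the only ring closed, forms as a six-membered cycloalkene by union of two terminal alkenes across the existing C5–C10 bond of ring B. No stereocentre is created: the trans ring fusion follows from the trans-diequatorial C10 vinyl and C5 arm fixed in step 8, and both C4 epimers can cyclise. The step needs chemoselectivity for the two monosubstituted alkenes over the trisubstituted conjugated C9=C11 enone and cyclisation over dimerisation; the hindered electron-poor enone should be inert to the catalyst and high dilution favours the six-membered closure.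

Step 11
Reactants: 17 dimethyl (5R,10R,13R)-8-oxo-17,18-dinorlabda-1,9(11)-diene-15,19-dioate
Product: 18 dimethyl (5R,9S,10R,13R)-8-oxo-17,18-dinorlabdane-15,19-dioate (C4 epimers)
Conditions: H2 (1 atm), Pd/C (palladium on carbon), EtOAc, rt
Reagents that add atoms: none
Why: heterogeneous hydrogenation saturates C1=C2 and the enone C9=C11, with hydrogen delivered to C9 anti to the axial C20 methyl to give the equatorial side chain, which is also the thermodynamic, epimerisable configuration.

Step 12
Reactants: 18 dimethyl (5R,9S,10R,13R)-8-oxo-17,18-dinorlabdane-15,19-dioate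
Product: 19 dimethyl (5R,9R,10R,13R)-18-norlabd-8(17)-ene-15,19-dioate (C4 epimers)
Conditions: Ph3PCH3Br, KOtBu, THF, 0 to 50 °C
Reagents that add atoms: methyltriphenylphosphonium bromide C[P+](c1ccccc1)(c1ccccc1)c1ccccc1.[Br-]
Why: Wittig methylenation converts the C8 ketone into the C8=C17 exocyclic alkene, the methyl esters being inert to the unstabilised ylide and any C9 epimerisation returning the favoured equatorial side chain.

Step 13
Reactants: 19 dimethyl (5R,9R,10R,13R)-18-norlabd-8(17)-ene-15,19-dioate
Product: 20 (5R,9R,10R,13R)-19-methoxy-19-oxo-18-norlabd-8(17)-en-15-oic acid (C4 epimers)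
Conditions: LiOH·H2O (1.3 equiv), THF/MeOH/H2O, 0 °C to rt; 1 M HCl
Reagents that add atoms: lithium hydroxide [Li+].[OH-]
Why: selective saponification, since hydroxide attacks the unhindered open-chain C15 methyl ester far faster than the α-branched ring-bound C19 ester.

Step 14
Reactants: 20 (5R,9R,10R,13R)-19-methoxy-19-oxo-18-norlabd-8(17)-en-15-oic acid
Product: 22 (4R,5S,9R,10S,13R)-19-methoxy-19-oxolabd-8(17)-en-15-oic acid, via dilithio ester enolate 21 (not isolated)
Conditions: LiN(iPr)2 (2.3 equiv), THF, −78 to −40 °C; MeI, −78 to 0 °C; 1 M HCl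
Reagents that add atoms: iodomethane CI
Why: ester enolate alkylation, in which the first equivalent of amide only forms the poorly acidic lithium carboxylate and the second deprotonates C4, and MeI then attacks the exocyclic C4 enolate from the equatorial face anti to the axial C20 methyl, giving the equatorial methyl and axial ester (4R) as in podocarpate-type alkylations.

Step 15
Reactants: 22 (4R,5S,9R,10S,13R)-19-methoxy-19-oxolabd-8(17)-en-15-oic acid
Product: 23 (4R,5S,9R,10S,13R)-19-hydroxylabd-8(17)-en-15-oic acid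
Conditions: LiEt3BH (5 equiv), THF, 0 °C to rt; 1 M HCl
Reagents that add atoms: none
Why: hydride reduction, in which LiEt3BH first forms the lithium carboxylate, which it does not reduce, and then reduces the hindered axial methyl ester to the C19 primary alcohol without touching the alkene.

Step 16
Reactants: 23 (4R,5S,9R,10S,13R)-19-hydroxylabd-8(17)-en-15-oic acid; 24 (2R)-2-methylbutanoic acid
Product: 27 (3R)-3-methyl-5-[(1R,4aS,5R,8aS)-5,8a-dimethyl-2-methylidene-5-({[(2R)-2-methylbutanoyl]oxy}methyl)decahydronaphthalen-1-yl]pentanoic acid, via (2R)-2-methylbutanoic anhydride 25 (not isolated), via C15 mixed anhydride 26 (not isolated)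
Conditions: 24 (6 equiv), DCC (3 equiv), CH2Cl2, 0 °C; then 23, DMAP, pyridine, rt to 40 °C; then H2O, rt
Reagents that add atoms: water O
Why: DMAP-catalysed acyl transfer from the preformed symmetrical anhydride (no carbodiimide left to activate the substrate acid) should esterify the neopentyl C19 alcohol without loss of the (2R) centre, and the mixed anhydride formed at C15 is hydrolysed back to the acid when water is added.

Compound list
1 | 2-methylcyclohex-2-en-1-one | CC1=CCCCC1=O | starting material
2 | (1R)-2-methylcyclohex-2-en-1-ol | CC1=CCCC[C@H]1O | intermediate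
3 | pent-4-enoyl chloride | C=CCCC(=O)Cl | starting material
4 | (1R)-2-methylcyclohex-2-en-1-yl pent-4-enoate | CC1=CCCC[C@H]1OC(=O)CCC=C | intermediate
5 | trimethylsilyl ketene acetal of 4 (trimethyl{1-[(1R)-2-methylcyclohex-2-en-1-yloxy]penta-1,4-dienyloxy}silane) | CC1=CCCC[C@H]1OC(O[Si](C)(C)C)=CCC=C | intermediate
6 | trimethylsilyl 2-[(1R)-2-methylcyclohex-2-en-1-yl]pent-4-enoate (C4 epimers) | CC1=CCCC[C@@H]1C(CC=C)C(=O)O[Si](C)(C)C | intermediate
7 | 2-[(1R)-2-methylcyclohex-2-en-1-yl]pent-4-enoic acid (C4 epimers) | CC1=CCCC[C@@H]1C(CC=C)C(=O)O | intermediate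
8 | methyl 2-[(1R)-2-methylcyclohex-2-en-1-yl]pent-4-enoate (C4 epimers) | CC1=CCCC[C@@H]1C(CC=C)C(=O)OC | intermediate
9 | methyl 2-[(1R)-2-methyl-4-oxocyclohex-2-en-1-yl]pent-4-enoate (C4 epimers) | CC1=CC(=O)CC[C@@H]1C(CC=C)C(=O)OC | intermediate
10 | (3R)-5-methoxy-3-methyl-5-oxopentanoic acid (methyl hydrogen (R)-3-methylglutarate) | OC(=O)C[C@@H](C)CC(=O)OC | starting material
11 | methyl (3R)-5-hydroxy-3-methylpentanoate | OCC[C@@H](C)CC(=O)OC | intermediate
12 | methyl (3R)-3-methyl-5-oxopentanoate | O=CC[C@@H](C)CC(=O)OC | intermediate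
13 | methyl 2-[(1R,2R)-4-(bromomagnesiooxy)-2-ethenyl-2-methylcyclohex-3-en-1-yl]pent-4-enoate (C8 enolate; vinyl trans to the C5 arm) | Br[Mg]OC1CC[C@H](C(CC=C)C(=O)OC)[C@@](C)(C=C)C=1 | intermediate
14 | methyl (3R)-5-[(2R,3R)-2-ethenyl-3-(1-methoxy-1-oxopent-4-en-2-yl)-2-methyl-6-oxocyclohexyl]-5-hydroxy-3-methylpentanoate (mixture at C4, C9, C11) | O=C1CC[C@H](C(CC=C)C(=O)OC)[C@@](C)(C=C)C1C(O)C[C@@H](C)CC(=O)OC | intermediate
15 | methyl (3R)-5-[(2R,3R)-2-ethenyl-3-(1-methoxy-1-oxopent-4-en-2-yl)-2-methyl-6-oxocyclohexyl]-5-(methanesulfonyloxy)-3-methylpentanoate (mixture at C4, C9, C11) | O=C1CC[C@H](C(CC=C)C(=O)OC)[C@@](C)(C=C)C1C(OS(C)(=O)=O)C[C@@H](C)CC(=O)OC | intermediate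
16 | methyl (3R)-5-[(2R,3R)-2-ethenyl-3-(1-methoxy-1-oxopent-4-en-2-yl)-2-methyl-6-oxocyclohexylidene]-3-methylpentanoate (C4 epimers) | O=C1CC[C@H](C(CC=C)C(=O)OC)[C@@](C)(C=C)C1=CC[C@@H](C)CC(=O)OC | intermediate
17 | dimethyl (5R,10R,13R)-8-oxo-17,18-dinorlabda-1,9(11)-diene-15,19-dioate (trans-fused; C4 epimers) | O=C1CC[C@@H]2C(C(=O)OC)CC=C[C@@]2(C)C1=CC[C@@H](C)CC(=O)OC | intermediate
18 | dimethyl (5R,9S,10R,13R)-8-oxo-17,18-dinorlabdane-15,19-dioate (C4 epimers) | O=C1CC[C@@H]2C(C(=O)OC)CCC[C@@]2(C)[C@@H]1CC[C@@H](C)CC(=O)OC | intermediate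
19 | dimethyl (5R,9R,10R,13R)-18-norlabd-8(17)-ene-15,19-dioate (C4 epimers) | C=C1CC[C@@H]2C(C(=O)OC)CCC[C@@]2(C)[C@@H]1CC[C@@H](C)CC(=O)OC | intermediate
20 | (5R,9R,10R,13R)-19-methoxy-19-oxo-18-norlabd-8(17)-en-15-oic acid (C4 epimers) | C=C1CC[C@@H]2C(C(=O)OC)CCC[C@@]2(C)[C@@H]1CC[C@@H](C)CC(=O)O | intermediate
21 | dilithium species of 20: C15 lithium carboxylate with C4=C19 lithium ester enolate | C=C1CC[C@@H]2C(=C(OC)O[Li])CCC[C@@]2(C)[C@@H]1CC[C@@H](C)CC(=O)O[Li] | intermediate
22 | (4R,5S,9R,10S,13R)-19-methoxy-19-oxolabd-8(17)-en-15-oic acid (axial C19 ester, equatorial C18 methyl) | C=C1CC[C@@H]2[C@](C)(C(=O)OC)CCC[C@@]2(C)[C@@H]1CC[C@@H](C)CC(=O)O | intermediate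
23 | (4R,5S,9R,10S,13R)-19-hydroxylabd-8(17)-en-15-oic acid | C=C1CC[C@@H]2[C@](C)(CO)CCC[C@@]2(C)[C@@H]1CC[C@@H](C)CC(=O)O | intermediate
24 | (2R)-2-methylbutanoic acid | CC[C@@H](C)C(=O)O | starting material
25 | (2R)-2-methylbutanoic anhydride | CC[C@@H](C)C(=O)OC(=O)[C@H](C)CC | intermediate
26 | mixed anhydride of 27 at C15 with (2R)-2-methylbutanoic acid | C=C1CC[C@@H]2[C@](C)(COC(=O)[C@H](C)CC)CCC[C@@]2(C)[C@@H]1CC[C@@H](C)CC(=O)OC(=O)[C@H](C)CC | intermediate
27 | (3R)-3-methyl-5-[(1R,4aS,5R,8aS)-5,8a-dimethyl-2-methylidene-5-({[(2R)-2-methylbutanoyl]oxy}methyl)decahydronaphthalen-1-yl]pentanoic acid (labdane numbering 4R,5S,9R,10S,13R) | C=C1CC[C@@H]2[C@](C)(COC(=O)[C@H](C)CC)CCC[C@@]2(C)[C@@H]1CC[C@@H](C)CC(=O)O | target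

Total step count: 16. Longest linear sequence: 14 steps (steps 1–5 and 8–16); steps 6–7 prepare aldehyde 12 and converge at step 8.

Steps most likely to fail

1. Step 8. The conjugate addition must build the C10 quaternary centre next to the substituted C5. Direct 1,2-addition of the Grignard reagent, enolisation of the enone, or retro-aldol loss of the adduct on work-up could erode the coupling. Fallback, from 9 back to 14: the vinyl addition is run with CuBr·SMe2 and Me3SiCl, so that the enolate is trapped and isolated as the silyl enol ether methyl 2-[(1R,2R)-2-ethenyl-2-methyl-4-(trimethylsilyloxy)cyclohex-3-en-1-yl]pent-4-enoate F1. F1 is then joined to 12 in a separate TiCl4-mediated Mukaiyama aldol addition at −78 °C, which gives 14.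

2. Step 5. Radical hydrogen abstraction may be poorly site-selective, with attack at the allylic methylene of the pentenyl chain, at C5–H or at the C20 methyl, or with over-oxidation. Fallback, from 8 back to 9, replaces the C–H oxidation by a polar 1,3-oxygen transposition. mCPBA epoxidises the trisubstituted ring alkene to methyl 2-[(2R)-1-methyl-7-oxabicyclo[4.1.0]heptan-2-yl]pent-4-enoate F2. PhSeNa (from PhSeSePh and NaBH4, EtOH) opens the epoxide at the less hindered C9 to methyl 2-[(1R)-2-hydroxy-2-methyl-3-(phenylselanyl)cyclohexyl]pent-4-enoate F3. H2O2 oxidation and selenoxide syn-elimination toward C8 give the tertiary allylic alcohol methyl 2-[(1R)-2-hydroxy-2-methylcyclohex-3-en-1-yl]pent-4-enoate F4. Pyridinium chlorochromate (C5H5NH)[CrO3Cl] then effects the oxidative allylic transposition (Babler–Dauben oxidation) to enone 9.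

3. Step 14. Chemoselectivity may be lost through deprotonation α to the carboxylate or O-methylation of the carboxylate, or the methyl group may enter from the wrong face. Fallback, from 20 back to 22, masks the carboxyl as a base-stable group without acidic α-hydrogens. Acid 20 is esterified with 3-methyl-3-oxetanemethanol (DCC, DMAP) to the (3-methyloxetan-3-yl)methyl ester F5. BF3·OEt2 rearranges F5 to the 4-methyl-2,6,7-trioxabicyclo[2.2.2]octane ortho ester F6. LiN(iPr)2 and MeI then methylate only C4, giving the ortho ester F7 with the axial C19 ester. Aqueous NaHSO4 opens the ortho ester to the 3-hydroxy-2-(hydroxymethyl)-2-methylpropyl ester F8, and LiOH saponifies this unhindered ester, leaving the hindered axial C19 ester, to give 22.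

Further compounds
F1 | step 8 | methyl 2-[(1R,2R)-2-ethenyl-2-methyl-4-(trimethylsilyloxy)cyclohex-3-en-1-yl]pent-4-enoate (C4 epimers) | C[Si](C)(C)OC1CC[C@H](C(CC=C)C(=O)OC)[C@@](C)(C=C)C=1
F2 | step 5 | methyl 2-[(2R)-1-methyl-7-oxabicyclo[4.1.0]heptan-2-yl]pent-4-enoate (epoxide diastereomers) | CC12OC1CCC[C@@H]2C(CC=C)C(=O)OC
F3 | step 5 | methyl 2-[(1R)-2-hydroxy-2-methyl-3-(phenylselanyl)cyclohexyl]pent-4-enoate | CC1(O)C([Se]c2ccccc2)CCC[C@@H]1C(CC=C)C(=O)OC
F4 | step 5 | methyl 2-[(1R)-2-hydroxy-2-methylcyclohex-3-en-1-yl]pent-4-enoate | CC1(O)C=CCC[C@@H]1C(CC=C)C(=O)OC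
F5 | step 14 | (3-methyloxetan-3-yl)methyl ester of 20 at C15 (C4 epimers) | C=C1CC[C@@H]2C(C(=O)OC)CCC[C@@]2(C)[C@@H]1CC[C@@H](C)CC(=O)OCC1(C)COC1
F6 | step 14 | methyl (5R,9R,10R,13R)-15-nor-14-(4-methyl-2,6,7-trioxabicyclo[2.2.2]octan-1-yl)-18-norlabd-8(17)-en-19-oate (C15 ortho ester of 20; C4 epimers) | C=C1CC[C@@H]2C(C(=O)OC)CCC[C@@]2(C)[C@@H]1CC[C@@H](C)CC34OCC(C)(CO3)CO4
F7 | step 14 | C4-methylated ortho ester (4R; axial C19 methyl ester, C15 as 4-methyl-2,6,7-trioxabicyclo[2.2.2]octan-1-yl) | C=C1CC[C@@H]2[C@](C)(C(=O)OC)CCC[C@@]2(C)[C@@H]1CC[C@@H](C)CC34OCC(C)(CO3)CO4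
F8 | step 14 | 3-hydroxy-2-(hydroxymethyl)-2-methylpropyl ester of 22 at C15 | C=C1CC[C@@H]2[C@](C)(C(=O)OC)CCC[C@@]2(C)[C@@H]1CC[C@@H](C)CC(=O)OCC(C)(CO)CO
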